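Locants: ring B = C1 (sp2, CH3), C2 (=CH), C3 (CHOH), C4 (CHBr), C5 (CMe2), C6 (spiro); ring A = C6, C7H2, C8H2, C9 (sp2, CH3), C10 (sp2, Br), C11H2.
Feature used: in ring A the bromine-bearing C10 is a single carbon between C9 and the C11 methylene on spiro C6. The other five ring A atoms (C11–C6–C7–C8–C9) can therefore come from a spiro vinylcyclopropane (three-membered ring C6/C7/C11, propenyl C8=C9), and C10 from CO.
Endgame disconnections: C3–OH from the ring B enone (1,2-reduction); C4–Br from the cross-conjugated dienol ether; C10–Br from the C9=C10 enol triflate, made regiospecifically by conjugate hydride addition to the C8=C9–C10=O enone.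
Key disconnection: [5+1] carbonylation (makes C10–C11 and C9–C10, breaks C7–C11). The vinylcyclopropane goes back through aldehyde and ester to a catalytic asymmetric cyclopropanation of the exocyclic methylene on ketal-protected ring B.
Ring order: ring B is bought (ketoisophorone), the cyclopropane is built on C6 (this sets the spiro stereocentre), and ring A is closed last by the carbonylation.

Key step: step 7

Remark: the SMILES is read as (3S,4S,6S). Viewed with C1→C6 running clockwise, C4–Br and C11 point to the viewer (top face) and C3–OH and C7 point away (bottom face), so bromine and hydroxyl are trans.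

Step 1
Reactants: 1 ketoisophorone; 2 ethylene glycol
Product: 3 C3 monoketal of ketoisophorone
Conditions: 2 (1.2 equiv), p-TsOH·H2O (cat), toluene, Dean–Stark, reflux
Reagents that add atoms: ethylene glycol, OCCO
Why: Acid-catalysed ketalisation with azeotropic water removal takes only the C3 carbonyl, because the C6 carbonyl is walled in by the C5 gem-dimethyl group and the substituted C1, and the C1=C2 bond does not migrate since it stays conjugated with C6=O.

Step 2
Reactants: 3 C3 monoketal; 4 methyltriphenylphosphonium bromide
Product: 5 exocyclic diene (C6=CH2 next to C1=C2)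
Conditions: 4, KOt-Bu, toluene, 0 °C then 90 °C
Reagents that add atoms: methyltriphenylphosphonium bromide, C[P+](c1ccccc1)(c1ccccc1)c1ccccc1.[Br-]
Why: Wittig methylenation with the small unstabilised ylide copes with the hindered C6 ketone at elevated temperature because this ketone has no enolisable α-hydrogen, and the basic medium leaves the ketal intact.

Step 3
Reactants: 5 exocyclic diene; 6 tert-butyl diazoacetate
Product: 7 spiro cyclopropane tert-butyl ester (6S,7R; ester on C7 cis to C1)
Conditions: (CuOTf)2·C6H6 (1 mol %), 2,2′-isopropylidenebis[(4S)-4-tert-butyl-2-oxazoline] (2.2 mol %), CH2Cl2, rt, 6 (3 equiv) by syringe pump; chromatography removes the minor diastereomer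
Reagents that add atoms: tert-butyl diazoacetate, CC(C)(C)OC(=O)C=[N+]=[N-]
Why: Copper–bis(oxazoline) carbene transfer (catalytic asymmetric cyclopropanation) attacks the open CH2 terminus of the diene, the ligand fixing C7 as R and the bulky ester turning away from the C5 gem-dimethyl group (cis to C1), which together fix C6 as S; the minor diastereomer (ester cis to C5) has the same C7 but the opposite C6 configuration, and since C7 is erased in step 7 it must be removed here so that the optical purity of the spiro centre is not diluted.

Step 4
Reactants: 7 spiro cyclopropane tert-butyl ester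
Product: 8 cyclopropylmethanol (6S,7R)
Conditions: LiAlH4, THF, 0 °C to rt; aqueous NaOH work-up
Reagents that add atoms: none
Why: Hydride reduction of the ester to the primary alcohol touches neither the ketal, the alkene nor the unactivated cyclopropane, and leaves C6 and C7 unchanged.

Step 5
Reactants: 8 cyclopropylmethanol
Product: 9 cyclopropanecarbaldehyde (6S,7R)
Conditions: (n-Pr4N)RuO4 (5 mol %), N-methylmorpholine N-oxide, 4 Å MS, CH2Cl2, rt
Reagents that add atoms: none
Why: The Ley–Griffith oxidation runs under neutral anhydrous conditions, stops at the aldehyde and spares the acid-labile allylic ketal, and any epimerisation at C7 would be harmless because only C6 is carried through to the target.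

Step 6
Reactants: 9 cyclopropanecarbaldehyde; 10 5-(ethylsulfonyl)-1-phenyl-1H-tetrazole
Product: 11 spiro[2.5] E-propenylcyclopropane of ketal-protected ring B (6S,7S)
Conditions: 10, KN(SiMe3)2, DME, −60 °C; then 9, −60 °C to rt
Reagents that add atoms: 5-(ethylsulfonyl)-1-phenyl-1H-tetrazole, CCS(=O)(=O)c1nnnn1-c1ccccc1
Why: The Julia–Kocienski olefination of an α-branched aldehyde with a phenyltetrazolyl sulfone and a potassium base in DME runs through the anti adduct, Smiles rearrangement and stereospecific elimination, which should give the E-propenyl group without touching C6 or C7 (the C7 descriptor changes only through the priority rules).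

Step 7
Reactants: 11 spiro[2.5] E-propenylcyclopropane; 12 carbon monoxide
Product: 14 conjugated spiro[5.5] enone (6R; C10 ketone; C8=C9 alkene), via deconjugated enone 13 (not isolated)
Conditions: Fe(CO)5 (2 equiv), CO (1 atm), i-PrOH, hν (medium-pressure Hg lamp, Pyrex), rt; then DBU, rt; air, filtration through silica
Reagents that add atoms: carbon monoxide, [C-]#[O+] (passed on through the coordination sphere of Fe(CO)5, [Fe].[C-]#[O+].[C-]#[O+].[C-]#[O+].[C-]#[O+].[C-]#[O+])
Why: Photolysis strips CO from Fe(CO)5, the Fe(CO)4 fragment binds the E-propenyl group (the least hindered alkene) and inserts into the adjacent C7–C11 cyclopropane bond to give a ferracyclohexene with a σ-bond to C11 and an η3-allyl over C7–C8–C9, after which CO migrates into the Fe–C11 bond (C10–C11 made) and reductive elimination joins the acyl carbon to the allyl terminus C9 (C9–C10 made). The closest known reaction type is the photochemical Fe(CO)5-mediated carbonylation of alkenylcyclopropanes to 2,5-substituted cyclohexenones, with the rhodium-catalysed [5+1] of vinylcyclopropanes and CO as its thermal counterpart. Ring A closes as a formal [5+1] cycloaddition, by reductive elimination from the ring-expanded acyl ferracycle, and DBU then moves the C7=C8 bond of 13 into conjugation as C8=C9. No lasting stereocentre is created: C9 of 13 is flattened by DBU, C7 ceases to be stereogenic, and C6 keeps its spatial arrangement because all bonds made and broken lie at C7, C9, C10 and C11 (its descriptor changes from S to R only through the priority rules). The step needs cleavage of C7–C11 rather than of the doubly allylic C6–C7 bond, and it needs the C1=C2 bond to stay out; iron is kept off the fully substituted C6 by the C5 gem-dimethyl and C1 methyl groups, and the ring B alkene is locked with C2 pointing away from the cyclopropane, so it can neither close a metallacycle nor enter a divinylcyclopropane rearrangement with the cis propenyl group. The E geometry places the C9 methyl group syn on the allyl unit, which is the less crowded arrangement.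

Step 8
Reactants: 14 conjugated spiro[5.5] enone
Product: 16 C9=C10 enol triflate (6R), via lithium enolate 15 (not isolated)
Conditions: LiBH(s-Bu)3 (1.05 equiv), THF, −78 °C; then PhNTf2, −78 °C to rt
Reagents that add atoms: N-phenylbis(trifluoromethanesulfonimide), O=S(=O)(N(c1ccccc1)S(=O)(=O)C(F)(F)F)C(F)(F)F
Why: The bulky borohydride adds hydride 1,4 to a cyclohexenone whose β-carbon C8 carries only hydrogen, which places the enolate specifically across C9=C10 and not towards C11, and O-sulfonylation freezes this regiochemistry as the tetrasubstituted enol triflate (conjugate reduction with enolate trapping).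

Step 9
Reactants: 16 C9=C10 enol triflate
Product: 17 C10 vinyl bromide with ring B ketal (6R)
Conditions: [Cp*Ru(MeCN)3]OTf (5 mol %), LiBr (3 equiv), 1,3-dimethyl-2-imidazolidinone, rt to 60 °C
Reagents that add atoms: lithium bromide, [Li+].[Br-]
Why: Ruthenium-catalysed triflate–halide exchange (oxidative addition of the alkenyl triflate to the Cp*Ru cation, then C–Br bond formation with bromide) replaces OTf by Br at the same carbon under neutral conditions that the ketal and the C1=C2 bond tolerate.

Step 10
Reactants: 17 C10 vinyl bromide with ring B ketal
Product: 18 ring B enone (6R)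
Conditions: 1 M HCl, THF, rt
Reagents that add atoms: water, O
Why: Mild aqueous acid hydrolyses the allylic ketal quickly through an allyl-stabilised oxocarbenium ion, while the vinyl bromide and the quaternary C6 are inert and the C1=C2 bond ends up conjugated with C3=O.

Step 11
Reactants: 18 ring B enone
Product: 21 equatorial C4 bromo enone (4S,6S), via silyl dienol ether 19 (not isolated), via axial C4 bromide 20 (not isolated)
Conditions: LiN(i-Pr)2, THF, −78 °C, then Me3SiCl; crude 19, NBS, THF, −78 to 0 °C; short silica plug; DBU (0.2 equiv), CH2Cl2, 0 °C to rt
Reagents that add atoms: chlorotrimethylsilane, C[Si](C)(C)Cl; N-bromosuccinimide, O=C1CCC(=O)N1Br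
Why: Kinetic α′-deprotonation at C4 and silylation give the cross-conjugated dienol ether, whose only nucleophilic carbon is C4, so NBS brominates there and not at C2, the C1 methyl group or the deactivated C9=C10 bond (silyl enol ether bromination); bromine should first enter axially, anti to the pseudoaxial C5 methyl group, to give 20, and because C5 carries no hydrogen (no elimination) base-mediated enolisation can then convert 20 into the more stable 21, in which bromine is equatorial on the top face in the ring B pucker that has C7 pseudoaxial and C11 pseudoequatorial and so keeps the C1 methyl group away from C8H2.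

Step 12
Reactants: 21 equatorial C4 bromo enone
Product: 22 target (3S,4S,6S)
Conditions: NaBH4, CeCl3·7H2O, MeOH, −78 to −40 °C; aqueous NH4Cl quench
Reagents that add atoms: none
Why: The Luche reduction gives clean 1,2-addition, and the small methoxyborohydride should enter axially from the top face, because equatorial entry would drive the developing alkoxide past the eclipsing equatorial C4–Br bond into a position syn-axial to a C5 methyl group, so the hydroxyl group ends pseudoequatorial on the bottom face (3S), trans to bromine, while low temperature and a neutral quench keep the bromohydrin from closing to an epoxide.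

Compound list
1 | ketoisophorone (2,6,6-trimethylcyclohex-2-ene-1,4-dione) | CC1=CC(=O)CC(C)(C)C1=O | starting material
2 | ethylene glycol | OCCO | starting material
3 | C3 monoketal of ketoisophorone (7,9,9-trimethyl-1,4-dioxaspiro[4.5]dec-6-en-8-one) | CC1=CC2(OCCO2)CC(C)(C)C1=O | intermediate
4 | methyltriphenylphosphonium bromide | C[P+](c1ccccc1)(c1ccccc1)c1ccccc1.[Br-] | starting material
5 | exocyclic diene (7,9,9-trimethyl-8-methylidene-1,4-dioxaspiro[4.5]dec-6-ene) | CC1=CC2(OCCO2)CC(C)(C)C1=C | intermediate
6 | tert-butyl diazoacetate | CC(C)(C)OC(=O)C=[N+]=[N-] | starting material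
7 | spiro cyclopropane tert-butyl ester, cyclopropane C6/C7/C11, ester on C7 cis to C1, (6S,7R) | CC1=CC2(OCCO2)CC(C)(C)[C@@]13C[C@H]3C(=O)OC(C)(C)C | intermediate
8 | cyclopropylmethanol, CH2OH on C7 cis to C1, (6S,7R) | CC1=CC2(OCCO2)CC(C)(C)[C@@]13C[C@H]3CO | intermediate
9 | cyclopropanecarbaldehyde, CHO on C7 cis to C1, (6S,7R) | CC1=CC2(OCCO2)CC(C)(C)[C@@]13C[C@H]3C=O | intermediate
10 | 5-(ethylsulfonyl)-1-phenyl-1H-tetrazole | CCS(=O)(=O)c1nnnn1-c1ccccc1 | starting material
11 | spiro[2.5] E-propenylcyclopropane of ketal-protected ring B, propenyl on C7 cis to C1, (6S,7S) | CC1=CC2(OCCO2)CC(C)(C)[C@@]13C[C@H]3/C=C/C | intermediate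
12 | carbon monoxide | [C-]#[O+] | starting material
13 | deconjugated spiro[5.5] enone, C10 ketone, C7=C8 alkene, (6S), both C9 epimers | CC1=CC2(OCCO2)CC(C)(C)[C@]13C=CC(C)C(=O)C3 | intermediate
14 | conjugated spiro[5.5] enone, C10 ketone, C8=C9 alkene, (6R) | CC1=CC2(OCCO2)CC(C)(C)[C@]13CC=C(C)C(=O)C3 | intermediate
15 | lithium C9=C10 enolate (6R) | CC1=CC2(OCCO2)CC(C)(C)[C@]13CCC(C)=C([O-])C3.[Li+] | intermediate
16 | C9=C10 enol triflate (6R) | CC1=CC2(OCCO2)CC(C)(C)[C@]13CCC(C)=C(OS(=O)(=O)C(F)(F)F)C3 | intermediate
17 | C10 vinyl bromide with ring B ketal (6R) | CC1=CC2(OCCO2)CC(C)(C)[C@]13CCC(C)=C(Br)C3 | intermediate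
18 | ring B enone, C3 ketone, C1=C2 alkene, (6R) | CC1=CC(=O)CC(C)(C)[C@]12CCC(C)=C(Br)C2 | intermediate
19 | cross-conjugated trimethylsilyl dienol ether, C1=C2 and C3=C4, (6S) | CC1=CC(O[Si](C)(C)C)=CC(C)(C)[C@]12CCC(C)=C(Br)C2 | intermediate
20 | axial C4 bromo enone, bromine on the bottom face, (4R,6S) | CC1=CC(=O)[C@H](Br)C(C)(C)[C@]12CCC(C)=C(Br)C2 | intermediate
21 | equatorial C4 bromo enone, bromine on the top face, (4S,6S) | CC1=CC(=O)[C@@H](Br)C(C)(C)[C@]12CCC(C)=C(Br)C2 | intermediate
22 | (3S,4S,6S)-4,10-dibromo-1,5,5,9-trimethylspiro[5.5]undeca-1,9-dien-3-ol (locants of the overview) | CC1=C[C@H](O)[C@@H](Br)C(C)(C)[C@]12CCC(C)=C(Br)C2 | target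

Total step count: 12. Longest linear sequence: 12 steps (1 to 22).

Steps most likely to fail

**Step 7.** Three things may go wrong. Iron may insert into the electronically weaker, doubly allylic C6–C7 bond. The disubstituted propenyl group may bind the metal too weakly next to the crowded spiro centre. The enone may degrade under prolonged irradiation. The fallback sets out from aldehyde 9 and comes back at 14. It drops light and stoichiometric iron and separates the C9 methyl group from the ring closure.
- Wittig methylenation of 9 with the ylide from 4 gives the monosubstituted vinylcyclopropane F1, the alkene class that binds late metals best.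
- Thermal catalytic [5+1] carbonylation with cationic monovalent rhodium ([Rh(CO)2Cl]2, dppp, AgSbF6, 0.2 atm CO in N2, 1,2-dichloroethane, 4 Å MS, 85 °C) should give the deconjugated nor-methyl enone F2.
- DBU converts F2 into the conjugated nor-methyl enone F3.
- Pyridine-mediated α-iodination (I2, pyridine, CH2Cl2) gives the C9 iodo enone F4.
- Negishi coupling (MeZnCl, Pd(PPh3)4, THF, rt) installs the methyl group and returns 14.

**Step 11.** The equilibrium between the C4 epimers may be too shallow, or the amine base may cause deconjugation of the enone or loss of bromine before equilibrium is reached. The fallback sets out from the mixture of 20 and 21 and comes back at 21. It replaces thermodynamic control by kinetic protonation, so hydrogen rather than bromine is the last electrophile to arrive at C4.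
- LiN(SiMe3)2 in THF at −78 °C converts both epimers into the same lithium bromo enolate F5.
- F5 is quenched at −78 °C with acetic acid. The proton should enter axially from the bottom face, anti to the pseudoaxial C5 methyl group. This is the face bromine itself prefers, so bromine is pushed to the equatorial top position of 21.

**Step 12.** The pseudoaxial C5 methyl group lies on the face that hydride must use, so facial selectivity may be poor or may turn towards equatorial entry and the C3 epimer. The fallback sets out from 21 and comes back at 22. It accepts the steric bias and corrects C3 afterwards.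
- The bulky, oxygen-bound hydride i-Bu2AlH (CH2Cl2, −78 °C) should attack from the bottom face and give the cis bromohydrin F6 (axial 3R alcohol).
- Mitsunobu inversion (4-nitrobenzoic acid, PPh3, DIAD, toluene, 0 °C to rt) displaces the axial oxyphosphonium group from the open bottom face and gives the inverted 4-nitrobenzoate F7.
- Brief methanolysis (K2CO3, MeOH, 0 °C) releases 22. Its diequatorial bromohydrin is slow to reach the diaxial geometry that epoxide closure requires.

Further compounds
F1 | step 7 | vinylcyclopropane, vinyl on C7 cis to C1 | CC1=CC2(OCCO2)CC(C)(C)[C@@]13C[C@H]3C=C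
F2 | step 7 | deconjugated nor-methyl enone, C7=C8 alkene | CC1=CC2(OCCO2)CC(C)(C)[C@]13C=CCC(=O)C3
F3 | step 7 | conjugated nor-methyl enone, C8=C9 alkene | CC1=CC2(OCCO2)CC(C)(C)[C@]13CC=CC(=O)C3
F4 | step 7 | C9 iodo enone | CC1=CC2(OCCO2)CC(C)(C)[C@]13CC=C(I)C(=O)C3
F5 | step 11 | lithium bromo enolate, C3=C4 | CC1=CC([O-])=C(Br)C(C)(C)[C@]12CCC(C)=C(Br)C2.[Li+]
F6 | step 12 | cis bromohydrin, C3 epimer of the target (3R,4S,6S) | CC1=C[C@@H](O)[C@@H](Br)C(C)(C)[C@]12CCC(C)=C(Br)C2
F7 | step 12 | inverted 4-nitrobenzoate (3S,4S,6S) | CC1=C[C@H](OC(=O)c3ccc(cc3)[N+](=O)[O-])[C@@H](Br)C(C)(C)[C@]12CCC(C)=C(Br)C2
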